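Whatever the temperature, each substrate that ends as target or as isomer of the product has taken one reagent, each self-condensation product has taken two, and the pairs hold none, so the charge of reagent is a budget that can be counted in turnovers.

| flask | substrate | reagent | temperature | remark | time |
|---|---|---|---|---|---|
| autumn | 0.27 M | 0.24 M | 48 °C | run made earlier |  |
| dusk | 0.60 M | 0.24 M | 64 °C | run made earlier |  |
| dawn | 0.40 M | 0.36 M | 48 °C | run made earlier |  |
| Tuesday's | 0.40 M | 0.240 M | 40 °C |  | 80 min |
| Sunday's | 0.40 M | 0.240 M | 55 °C |  | 80 min |
| Friday's | 0.40 M | 0.240 M | 70 °C |  | 80 min |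

- autumn (time / min: target / %, substrate / %): 3.00: 0.1, 99.0; 10.0: 1.1, 96.6; 15.0: 1.9, 95.0; 25.0: 4.8, 91.2; 40.0: 7.4, 89.6; 50.0: 11.1, 87.8
- dusk (time / min: target / %, substrate / %): 1.33: 0.8, 98.0; 2.00: 1.4, 96.9; 3.00: 1.4, 96.1; 6.00: 3.7, 94.7; 10.0: 6.8, 90.7; 15.0: 7.8, 88.4
- dawn (time / min: target / %, substrate / %): 4.00: 0.6, 99.6; 12.0: 4.1, 93.7; 20.0: 5.8, 93.4; 30.0: 7.5, 91.2; 50.0: 12.8, 86.1

(readings scatter by 1 percentage point)

1. which flask leads in amount of target, in percent of the substrate charged ("all alike" within 1.5 percentage points) (Tuesday's / Sunday's / Friday's / all alike)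
2. how much target is there at the end, in percent of the substrate charged: Tuesday's
3. how much target is there at the end, in percent of the substrate charged: Sunday's
4. how much target is there at the end, in percent of the substrate charged: Friday's

- the analysis behind the earlier runs scatters by 1 percentage point, standard deviation
- steps thought possible: substrate <-> tight pair; tight pair <-> loose pair; reagent + tight pair -> target; reagent + loose pair -> isomer of the product; 2 reagent -> self-condensation product

Two chemists dispute Friday's flask. The first counts turnovers of the substrate, which falls roughly first order. The last dusk reading gives a loss constant of 0.00822 min⁻¹, so 80 min at that rate are 0.658 turnovers, with 48.2% of the substrate lost. Friday's flask is hotter than dusk, so the first chemist expects more than that. This view has served so far: the dusk run had lost 0.0696 M of substrate against 0.24 M of reagent.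

The second chemist counts reagent. The reagent ceiling, c(reagent)/c(substrate) at the charge, is the limiting reagent's bound on target and isomer together, here 60.0%. Friday's loss at the dusk rate already asks 0.193 M of the 0.240 M charged, and self-condensation draws on the same budget, though no run read reagent. I side with the second chemist and expect target and isomer together in Friday's flask to stall under 60.0%.

The forecast leans on the first count, cut by the ceiling: Friday's leads, with Tuesday's at 10%, Sunday's at 22% and Friday's at 30% (19% to 41%), noting that “self-condensation is unmeasured”.

The flasks give 6.53% for Tuesday's, 18.0% for Sunday's and 22.6% for Friday's, so Friday's leads. Friday's substrate goes from 76.2% at 40.0 min to 72.4% at 80.0 min, with 1.85% of its reagent left. The first view keeps Tuesday's flask, where substrate goes evenly from 94.9% to 90.3% with 44.8% of the reagent left.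

    substrate ⇌ tight pair (K = 0.00874, k = 5.23 × 10⁻⁴ s⁻¹, Ea = 91.0 kJ mol⁻¹, ΔH = −44.0 kJ mol⁻¹)
    tight pair ⇌ loose pair (K = 0.350, k = 0.0654 s⁻¹, Ea = 97.0 kJ mol⁻¹, ΔH = −17.0 kJ mol⁻¹)
    reagent + tight pair → target (k = 0.201 M⁻¹ s⁻¹, Ea = 72.0 kJ mol⁻¹)
    reagent + loose pair → isomer of the product (k = 0.111 M⁻¹ s⁻¹, Ea = 54.0 kJ mol⁻¹)
    2 reagent → self-condensation product (k = 0.00306 M⁻¹ s⁻¹, Ea = 63.0 kJ mol⁻¹)
    (constants at 70 °C)

Of Friday's ceiling of 60.0%, target and isomer hold 26.8%, that is 0.107 M of reagent, while 0.0643 M of self-condensation product holds 0.129 M. The neighbouring flask is Friday's with 1.6 M of substrate, so 0.150 equiv of reagent and a ceiling of 15.0%. It ends with 0% of its reagent left, 9.43% of target and 1.69% of isomer of the product. The gap below its ceiling comes to 0.0621 M of reagent, and its 0.0310 M of self-condensation product holds 0.0620 M.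

The numbers in the tables come from a simulation with made-up constants.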